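## Retrosynthetic overview

1. Numbering used in the text: C1 lactone C=O, C2 CH2, C3 CH(OO), C4 C(CH3)(O-lactone), C5 ring CH2, C6 C(CH3)(chain)(OO). The C6 methyl comes last, by axial methylation of the cyclic peroxycarbenium ion of a 6-methoxy-1,2-dioxane. That dioxane comes from a butenolide ketone, H2O2 and MeOH (perketal, then 6-exo oxa-Michael at C3).
2. The butenolide ketone comes from a tertiary cyclobutanol by radical scission of a temporary C3–C6 bond. The Ph(CH2)12 chain is added as a Grignard reagent to the cyclobutanone carbon C6.
3. Enabling feature: C3 and C6, the two carbons that hold the O–O bridge of the 1,2-dioxane, stand 1,4 across the C4–C5 edge, and C3–C4 is also the fusion bond to the γ-lactone. Replacing O–O by a direct C3–C6 bond contracts the dioxane to a cyclobutanone fused to the lactone.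
4. In that bicycle C1–C2–C3–C6 is a succinyl chain and C4(CH3)(O)–C5 is an isopropenyl ester. An auxiliary-controlled intramolecular keteniminium/enol ester [2+2] therefore makes C5–C6 and C3–C4 in one operation from an acyclic succinamate.
5. Ring order: γ-lactone and temporary cyclobutane together (step 3), cyclobutane opened (step 6), 1,2-dioxane closed (step 7).

Key step: step 3

The auxiliary has to deliver the (1S,5S) bicycle 8. Both antipodes of the amine are commercial, and the sense of induction is to be established on the first run.

## Route

Step 1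
Reactants: 1 succinic anhydride; 2 trans-2,5-dimethylpyrrolidine (the enantiomer that gives (1S,5S)-8 in step 3)
Product: 3 4-(trans-2,5-dimethylpyrrolidin-1-yl)-4-oxobutanoic acid
Conditions: DMAP (cat.), CH2Cl2, 0 °C → reflux
Reagents that add atoms: none
Why: Aminolysis (ring opening) of the cyclic anhydride by the secondary amine stops at the amide acid because the carboxylate formed is unreactive, and no stereocentre is touched.

Step 2
Reactants: 3 amide acid; 4 propyne
Product: 5 prop-1-en-2-yl 4-(trans-2,5-dimethylpyrrolidin-1-yl)-4-oxobutanoate
Conditions: [RuCl2(p-cymene)(PPh3)] (2 mol %), propyne (excess, sealed vessel), toluene, 100 °C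
Reagents that add atoms: none
Why: Ruthenium-catalysed Markovnikov addition of a carboxylic acid to a terminal alkyne places the carboxylate on the internal carbon of propyne and gives the isopropenyl ester under neutral conditions that leave the tertiary amide untouched.

Step 3
Reactants: 5 isopropenyl succinamate
Product: 8 (1S,5S)-1-methyl-2-oxabicyclo[3.2.0]heptane-3,6-dione, via keteniminium triflate 6 (not isolated), via cyclobutaniminium triflate 7 (not isolated)
Conditions: Tf2O (1.1 equiv), 2,4,6-collidine (1.2 equiv), ClCH2CH2Cl (0.01 M), 0 → 80 °C; then H2O, aq. NaHCO3, rt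
Reagents that add atoms: water, O
Why: Proposed new method: O-triflation of the tertiary amide and loss of a C3 proton give the aldoketeniminium ion 6, whose electrophilic central carbon C6 is attacked by the nucleophilic CH2 terminus C5 of the isopropenyl ester while the enamine carbon C3 collapses on the methyl- and oxygen-stabilised C4, an asynchronous [2+2] that makes C5–C6 and C3–C4 in one event; hydrolysis of 7 then frees the ketone and the auxiliary. The closest known reaction types are the intramolecular keteniminium–olefin [2+2] of ω-alkenyl amides that carry chiral pyrrolidine auxiliaries (giving bicyclo[3.2.0]heptan-6-ones) and the ketene–enol ether [2+2] giving 3-alkoxycyclobutanones; new are the enol ester as 2π partner and the ester link in the tether. Ring closure: the C3–C4 bond closes the γ-lactone (five-membered, 5-exo-trig at the enol ester carbon C4, with C5 outside that ring), and C5–C6 together with C3–C4 closes the temporary cyclobutane in the fused, not bridged, [2+2] mode. Stereocontrol: the three-atom tether C2–C1–O allows only the cis fusion (H-3 cis to the C4 methyl; C3 is transient), and the C2-symmetric auxiliary, whose methyl groups flank the C=N+ π-face that C5 must approach, selects the alkene face and so sets C4 as S. Selectivity needed: amide over ester activation (the amide oxygen is by far the better nucleophile toward Tf2O), fused over bridged regiochemistry (the polarisation of CH2=C(CH3)O– is matched with the tether), and cyclisation over oligomerisation (keteniminium ions do not dimerise, so dilution and heat can funnel the minor s-E ester rotamer).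

Step 4
Reactants: 9 1,12-dibromododecane; 10 phenylmagnesium bromide
Product: 11 (12-bromododecyl)benzene
Conditions: 9 (3 equiv), Li2CuCl4 (3 mol %), THF–NMP, 0 °C → rt
Reagents that add atoms: none
Why: Copper-catalysed Grignard–alkyl bromide cross-coupling (Kochi type); the excess of the symmetrical dibromide holds the reaction at mono-arylation, and surplus 9 is removed by distillation.

Step 5
Reactants: 8 bicyclic keto lactone; 11 (12-bromododecyl)benzene
Product: 13 (1S,5R,6R)-6-hydroxy-1-methyl-6-(12-phenyldodecyl)-2-oxabicyclo[3.2.0]heptan-3-one, via alkylmagnesium bromide 12 (not isolated)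
Conditions: 11, Mg, THF, 40 °C; then LaCl3·2LiCl (0.3 equiv), 8, THF, −78 °C; sat. aq. NH4Cl at −78 °C
Reagents that add atoms: none
Why: Lanthanide-promoted Grignard 1,2-addition: the strained cyclobutanone is far more electrophilic than the γ-lactone, La(III) and −78 °C suppress enolisation, β-elimination of the C4 carboxylate and acyl migration in the alkoxide, attack should come from the convex face (cis to H-3 and the C4 methyl), and the new carbinol centre is erased in step 6.

Step 6
Reactants: 13 tertiary cyclobutanol
Product: 15 (S)-5-methyl-5-(2-oxo-14-phenyltetradecyl)furan-2(5H)-one, via β-iodo lactone 14 (not isolated)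
Conditions: PhI(OAc)2 (0.6 equiv), I2 (0.6 equiv), CH2Cl2, visible light, rt; then Et3N (1.2 equiv), 0 °C, short contact
Reagents that add atoms: none
Why: Hypoiodite alkoxy-radical β-fragmentation (Suárez reaction): the strained cyclobutyloxy radical cleaves toward the more substituted side, which breaks the temporary C3–C6 bond, makes C6 the ketone and leaves a secondary C3 radical that is iodinated, and brief Et3N treatment removes HI (E2/E1cB) to give the conjugated butenolide without touching C4.

Step 7
Reactants: 15 butenolide ketone
Product: 17 (4aS,7aS)-3-methoxy-4a-methyl-3-(12-phenyldodecyl)tetrahydrofuro[3,2-c][1,2]dioxin-6-one (6-methoxy analogue of the target, both C6 epimers), via hydroperoxy ketal 16 (not isolated)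
Conditions: urea·H2O2 (5 equiv), Sc(OTf)3 (10 mol %), MeOH, rt; evaporate; Et2NH (0.3 equiv), CF3CH2OH, rt
Reagents that add atoms: urea–hydrogen peroxide, NC(N)=O.OO; methanol, CO
Why: Acid-catalysed perhydrolysis of the ketone to the α-methoxy hydroperoxide followed by amine-catalysed intramolecular oxa-Michael addition (6-exo-trig) to the butenolide; the C4–C5–C6 tether reaches only the butenolide face cis to C5, so C3 is set S with a cis ring fusion by substrate control from C4, and the mixture at the ketal carbon C6 does not matter because step 8 ionises it.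

Step 8
Reactants: 17 6-methoxy-1,2-dioxane lactone
Product: 18 plakortolide L
Conditions: Me3Al (3 equiv), TMSOTf (0.2 equiv), CH2Cl2, −78 → −40 °C; then H2O
Reagents that add atoms: trimethylaluminium, C[Al](C)C
Why: Proposed new method: the Lewis acid pair ionises the exocyclic methoxy group to the cyclic peroxycarbenium ion (C6=O+–O), which Me3Al methylates along the axial trajectory of the half-chair that keeps the C4–O bond pseudoaxial and the C4 methyl pseudoequatorial, so the new methyl ends cis to the lactone oxygen and to C2 (6S) and the chain becomes equatorial, whereas the other half-chair would force the nucleophile syn-axial to the C4 methyl. The closest known reaction types are the Lewis acid mediated substitution of 3-alkoxy- and 3-acetoxy-1,2-dioxanes by allylsilanes, silyl enol ethers and silanes via peroxycarbenium ions (3,6-cis products) and the Me3Al methylation of cyclic oxocarbenium ions, also in peroxide-bearing trioxanes; new is a methylaluminium nucleophile on a peroxycarbenium ion.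

## Compound list

1 | succinic anhydride | O=C1CCC(=O)O1 | starting material
2 | trans-2,5-dimethylpyrrolidine (one enantiomer; the auxiliary is drawn without stereodescriptors throughout) | CC1CCC(C)N1 | starting material
3 | 4-(trans-2,5-dimethylpyrrolidin-1-yl)-4-oxobutanoic acid | CC1CCC(C)N1C(=O)CCC(=O)O | intermediate
4 | propyne | CC#C | starting material
5 | prop-1-en-2-yl 4-(trans-2,5-dimethylpyrrolidin-1-yl)-4-oxobutanoate | CC1CCC(C)N1C(=O)CCC(=O)OC(C)=C | intermediate
6 | keteniminium triflate (N+=C6=C3H–CH2–CO2-isopropenyl) | CC1CCC(C)[N+]1=C=CCC(=O)OC(C)=C.[O-]S(=O)(=O)C(F)(F)F | intermediate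
7 | cyclobutaniminium triflate of 8 | C[C@]12CC(=[N+]3C(C)CCC3C)[C@H]1CC(=O)O2.[O-]S(=O)(=O)C(F)(F)F | intermediate
8 | (1S,5S)-1-methyl-2-oxabicyclo[3.2.0]heptane-3,6-dione (cis-fused) | C[C@]12CC(=O)[C@H]1CC(=O)O2 | intermediate
9 | 1,12-dibromododecane | BrCCCCCCCCCCCCBr | starting material
10 | phenylmagnesium bromide | Br[Mg]c1ccccc1 | starting material
11 | (12-bromododecyl)benzene | BrCCCCCCCCCCCCc1ccccc1 | intermediate
12 | 12-phenyldodecylmagnesium bromide | Br[Mg]CCCCCCCCCCCCc1ccccc1 | intermediate
13 | (1S,5R,6R)-6-hydroxy-1-methyl-6-(12-phenyldodecyl)-2-oxabicyclo[3.2.0]heptan-3-one | C[C@]12C[C@](O)(CCCCCCCCCCCCc3ccccc3)[C@H]1CC(=O)O2 | intermediate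
14 | (5S)-4-iodo-5-methyl-5-(2-oxo-14-phenyltetradecyl)dihydrofuran-2(3H)-one (C3 epimers) | C[C@@]1(CC(=O)CCCCCCCCCCCCc2ccccc2)OC(=O)CC1I | intermediate
15 | (S)-5-methyl-5-(2-oxo-14-phenyltetradecyl)furan-2(5H)-one | C[C@@]1(CC(=O)CCCCCCCCCCCCc2ccccc2)OC(=O)C=C1 | intermediate
16 | (5S)-5-(2-hydroperoxy-2-methoxy-14-phenyltetradecyl)-5-methylfuran-2(5H)-one (ketal epimers) | C[C@@]1(CC(OC)(OO)CCCCCCCCCCCCc2ccccc2)OC(=O)C=C1 | intermediate
17 | (4aS,7aS)-3-methoxy-4a-methyl-3-(12-phenyldodecyl)tetrahydrofuro[3,2-c][1,2]dioxin-6-one (C6 epimers) | COC1(CCCCCCCCCCCCc2ccccc2)C[C@]2(C)OC(=O)C[C@@H]2OO1 | intermediate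
18 | plakortolide L, (3S,4aS,7aS)-3,4a-dimethyl-3-(12-phenyldodecyl)tetrahydrofuro[3,2-c][1,2]dioxin-6-one | C[C@]1(CCCCCCCCCCCCc2ccccc2)C[C@]2(C)OC(=O)C[C@@H]2OO1 | target

Total step count: 8. Longest linear sequence: 7 (steps 1, 2, 3, 5, 6, 7, 8).

## Steps most likely to fail

**Step 3 (Proposed new method).**
- What may go wrong: the preferred s-Z ester rotamer keeps the two π systems apart. The keteniminium ion may then be lost by proton transfer, by capture through the ester carbonyl oxygen or by oligomerisation. The developing C4 cation may also lose a proton instead of closing, and the auxiliary may discriminate the alkene faces poorly.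
- Fallback, from 11 back to 15, known chemistry that again makes C3–C4 and C5–C6 in one operation.
- The Grignard reagent 12 is acylated with N-methoxy-N-methylacetamide (Weinreb ketone synthesis) to 14-phenyltetradecan-2-one F1.
- Kinetic deprotonation (LDA, −78 °C) and N-phenyltriflimide give 14-phenyltetradec-1-en-2-yl triflate F2.
- Commercial (1,3-dioxan-2-ylethyl)magnesium bromide is added to isopropenylboronic acid pinacol ester to give the bromomagnesium boronate complex F3.
- F3 is coupled with F2 under Pd(OAc)2/MandyPhos, NaOTf (enantioselective conjunctive cross-coupling with a Pd-induced 1,2-metallate shift, ligand antipode chosen for the S series) to the tertiary boronic ester F4.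
- NaOH/H2O2 gives, with retention, the tertiary alcohol F5. Aqueous acid gives the lactol F6, and TEMPO/PhI(OAc)2 the γ-lactone F7.
- LDA/PhSeBr gives the α-phenylselanyl lactone F8, and H2O2 (selenoxide elimination) the methylene butenolide F9.
- Ozonolysis (O3, then Me2S) cleaves only the electron-rich 1,1-disubstituted alkene and gives 15.

**Step 8 (Proposed new method).**
- What may go wrong: Lewis acid induced O–O heterolysis (Hock/Criegee-type fragmentation), ionisation of the endocyclic C6–OO bond instead of C6–OMe, reduction of the peroxide by the alkylaluminium, or proton loss from the peroxycarbenium ion.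
- Fallback, from 15 back to 18, known chemistry.
- Takai–Lombardo methylenation (Zn, CH2Br2, TiCl4; non-basic, ketone-selective) gives the methylene butenolide F9.
- Mukaiyama–Isayama hydroperoxysilylation (Co(thd)2 cat., O2, Et3SiH, ClCH2CH2Cl) gives the triethylsilyl peroxide F10 as both C6 epimers.
- Aqueous HF in MeCN frees the tertiary hydroperoxide F11.
- Et2NH in CF3CH2OH closes the dioxane by oxa-Michael addition to give 18 together with the 6-epimer F12, which is removed by chromatography. This path gives up control at C6.

**Step 7.**
- What may go wrong: slow perketalisation of the hindered ketone, opening of the β-acyloxy ketone (loss of the C4 carboxylate, erosion of C4) before the ketone is masked, or nucleophilic epoxidation of the butenolide by residual H2O2 once the amine is added.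
- Fallback, from 13 back to 17, bypassing steps 6 and 7.
- Cobalt-catalysed aerobic ring expansion of the cyclobutanol (Co(acac)2 cat., O2, 1 atm) inserts O2 directly into the temporary C3–C6 bond. The sequence is alkoxy radical, scission to the C3 radical, O2 capture, then closure of the hydroperoxide on the C6 ketone.
- Only the hydroperoxide formed cis to the C5 arm can close. The product is the peroxyhemiketal F13.
- MeOH with catalytic TsOH and molecular sieves then converts F13 into 17.

## Further compounds

F1 | step 3 | 14-phenyltetradecan-2-one | CC(=O)CCCCCCCCCCCCc1ccccc1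
F2 | step 3 | 14-phenyltetradec-1-en-2-yl triflate | C=C(OS(=O)(=O)C(F)(F)F)CCCCCCCCCCCCc1ccccc1
F3 | step 3 | bromomagnesium boronate complex ([2-(1,3-dioxan-2-yl)ethyl](isopropenyl)(pinacolato)borate) | CC(=C)[B-]1(CCC2OCCCO2)OC(C)(C)C(C)(C)O1.[Mg+]Br
F4 | step 3 | tertiary boronic ester | C[C@@](B1OC(C)(C)C(C)(C)O1)(CCC1OCCCO1)CC(=C)CCCCCCCCCCCCc1ccccc1
F5 | step 3 | tertiary alcohol | C[C@@](O)(CCC1OCCCO1)CC(=C)CCCCCCCCCCCCc1ccccc1
F6 | step 3 | lactol | C[C@@]1(CC(=C)CCCCCCCCCCCCc2ccccc2)OC(O)CC1
F7 | step 3 | γ-lactone | C[C@@]1(CC(=C)CCCCCCCCCCCCc2ccccc2)OC(=O)CC1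
F8 | step 3 | α-phenylselanyl lactone | C[C@@]1(CC(=C)CCCCCCCCCCCCc2ccccc2)OC(=O)C([Se]c2ccccc2)C1
F9 | step 3 | methylene butenolide, (S)-5-methyl-5-(2-methylidene-14-phenyltetradecyl)furan-2(5H)-one | C[C@@]1(CC(=C)CCCCCCCCCCCCc2ccccc2)OC(=O)C=C1
F10 | step 8 | triethylsilyl peroxide (C6 epimers) | C[C@@]1(CC(C)(OO[Si](CC)(CC)CC)CCCCCCCCCCCCc2ccccc2)OC(=O)C=C1
F11 | step 8 | tertiary hydroperoxide (C6 epimers) | C[C@@]1(CC(C)(OO)CCCCCCCCCCCCc2ccccc2)OC(=O)C=C1
F12 | step 8 | 6-epimer of 18 | C[C@@]1(CCCCCCCCCCCCc2ccccc2)C[C@]2(C)OC(=O)C[C@@H]2OO1
F13 | step 7 | peroxyhemiketal (6-hydroxy analogue of 17) | OC1(CCCCCCCCCCCCc2ccccc2)C[C@]2(C)OC(=O)C[C@@H]2OO1
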